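**Retrosynthetic overview**

1. Numbering: dioxolane O1–O2–C3(CH3, CH2CO2H)–C4H2–C5(CH3, side chain), side chain C6–C17 (C7 = CHCH3, C12=C13, C16=C17–Ph). The 1,2-dioxolane is the only ring made and is closed last by forming C4–C3: a primary C4 radical, released by decarboxylation of a C5–CH2–CO2H arm, adds 5-exo to C3 of an (E)-β-peroxy-enoyl imide.
2. Enabling feature: C3 carries O2, a methyl and a CH2–C(=O) arm, so it can be presented as the sp2 β-carbon of a vinylogous perester with the O1–O2 bond as tether to C5. C5 is a tertiary peroxide carbon next to the ring CH2, so C4 can be unmasked as a radical from an acetic acid arm on C5.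
3. Acyclic peroxy acid ⇐ peroxy-Michael addition of a tertiary hydroperoxide to an N-but-2-ynoyl oxazolidinone; hydroperoxide ⇐ invertive perhydrolysis of a 2,2-disubstituted oxetane ⇐ catalytic asymmetric double methylene transfer to a methyl ketone (sets C5).
4. Methyl ketone ⇐ Cu-catalysed asymmetric conjugate methylation of an enone (sets C7) ⇐ Wittig ⇐ Julia–Kocienski (C12=C13) ⇐ Johnson–Claisen (C16=C17).
5. Stereocontrol: C7 and C5 by catalysis; C3 in the key step by a removable oxazolidinone auxiliary, because CH3 versus CH2R at C5 cannot bias the closure.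

Key step: step 14

Remark (assumption): in steps 8 and 9 the ligand or binaphthol enantiomer is the one that gives the stated configuration (Re-face methylation at C4 of 13; 2S epoxide), by analogy with simple alkyl enones and methyl ketones; the mirror-image ligand is used if the sense proves opposite.
Remark: compounds 1, 2, 5, 6, 12, 18 and 19 are taken as commercial.

**Route**

Step 1
Reactants: 1 1-phenylprop-2-en-1-ol; 2 triethyl orthoacetate
Product: 3 ethyl (4E)-5-phenylpent-4-enoate
Conditions: EtCO2H (cat.), neat, 140 °C, EtOH distilled off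
Reagents that add atoms: none
Why: Johnson–Claisen rearrangement, in which the chair [3,3] shift of the ketene acetal places phenyl equatorial and should give the E styrene.

Step 2
Reactants: 3 ethyl (4E)-5-phenylpent-4-enoate
Product: 4 (4E)-5-phenylpent-4-enal
Conditions: iBu2AlH (1.05 equiv), CH2Cl2, −78 °C; aqueous work-up
Reagents that add atoms: none
Why: partial ester reduction, since the aluminium hemiacetal is stable at −78 °C and releases the aldehyde only on work-up.

Step 3
Reactants: 5 ethyl 6-bromohexanoate; 6 1-phenyl-1H-tetrazole-5-thiol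
Product: 7 ethyl 6-[(1-phenyl-1H-tetrazol-5-yl)sulfanyl]hexanoate
Conditions: K2CO3, acetone, 50 °C
Reagents that add atoms: none
Why: SN2 S-alkylation of the soft thiolate at a primary bromide.

Step 4
Reactants: 7 ethyl 6-[(1-phenyl-1H-tetrazol-5-yl)sulfanyl]hexanoate
Product: 9 ethyl 6-[(1-phenyl-1H-tetrazol-5-yl)sulfonyl]hexanoate, via sulfoxide 8 (not isolated)
Conditions: 30% aq. H2O2, (NH4)6Mo7O24·4H2O (cat.), EtOH, 0 °C → rt
Reagents that add atoms: hydrogen peroxide, OO
Why: molybdate-catalysed sulfide-to-sulfone oxidation, which leaves the ester untouched.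

Step 5
Reactants: 9 ethyl 6-[(1-phenyl-1H-tetrazol-5-yl)sulfonyl]hexanoate; 4 (4E)-5-phenylpent-4-enal
Product: 10 ethyl (6E,10E)-11-phenylundeca-6,10-dienoate
Conditions: KN(SiMe3)2 added to both partners, DME, −60 °C → rt
Reagents that add atoms: none
Why: Julia–Kocienski olefination, where the phenyltetrazolyl sulfone with a potassium counter-ion in DME should favour the E alkene, and in-situ trapping of the α-sulfonyl carbanion by the aldehyde forestalls attack on the ester.

Step 6
Reactants: 10 ethyl (6E,10E)-11-phenylundeca-6,10-dienoate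
Product: 11 (6E,10E)-11-phenylundeca-6,10-dienal
Conditions: iBu2AlH (1.05 equiv), CH2Cl2, −78 °C; aqueous work-up
Reagents that add atoms: none
Why: partial ester reduction as in step 2; the isolated alkenes are inert to the hydride.

Step 7
Reactants: 11 (6E,10E)-11-phenylundeca-6,10-dienal; 12 1-(triphenyl-λ5-phosphanylidene)propan-2-one
Product: 13 (3E,9E,13E)-14-phenyltetradeca-3,9,13-trien-2-one
Conditions: CH2Cl2, 40 °C
Reagents that add atoms: none
Why: Wittig reaction of a stabilised ylide, which should give the E enone.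

Step 8
Reactants: 13 (3E,9E,13E)-14-phenyltetradeca-3,9,13-trien-2-one
Product: 14 (4R,9E,13E)-4-methyl-14-phenyltetradeca-9,13-dien-2-one
Conditions: MeMgBr, CuBr·SMe2 (5 mol%), 1-[2-(diphenylphosphino)ferrocenyl]ethyldicyclohexylphosphine (6 mol%, enantiomer per remark), t-BuOMe, −75 °C
Reagents that add atoms: methylmagnesium bromide, C[Mg]Br
Why: copper-catalysed asymmetric conjugate addition of a Grignard reagent to an acyclic enone, in which the chiral ferrocenyl diphosphine directs methyl to the Re face of C4 and so sets 4R (C7 of the target); the remote alkenes are not acceptors.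

Step 9
Reactants: 14 (4R,9E,13E)-4-methyl-14-phenyltetradeca-9,13-dien-2-one
Product: 16 (2S)-2-methyl-2-[(2R,7E,11E)-2-methyl-12-phenyldodeca-7,11-dien-1-yl]oxetane, via epoxide 15 (not isolated)
Conditions: Me3S(O)I, NaH, THF (ylide preformed); LaLi3(binaphthoxide)3 (5 mol%), (2,4,6-(MeO)3C6H2)3P=O (5 mol%), 5 Å MS, rt; then a second portion of ylide and catalyst, 45 °C
Reagents that add atoms: trimethylsulfoxonium iodide, C[S+](C)(C)=O.[I-]
Why: catalytic asymmetric Corey–Chaykovsky epoxidation, in which the lanthanum–lithium binaphthoxide complex delivers the methylide to one face of the methyl ketone and sets C5–O as the 2S epoxide under catalyst control, after which a second ylide opens the epoxide at its CH2 and the alkoxide displaces DMSO to close the oxetane with the C5–O bond and configuration retained.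

Step 10
Reactants: 16 (2S)-2-methyl-2-[(2R,7E,11E)-2-methyl-12-phenyldodeca-7,11-dien-1-yl]oxetane
Product: 17 (3R,5R,10E,14E)-3-hydroperoxy-3,5-dimethyl-15-phenylpentadeca-10,14-dien-1-ol
Conditions: anhydrous H2O2 in Et2O (excess), Me3SiOTf (0.2 equiv), −78 → 0 °C; aqueous work-up
Reagents that add atoms: hydrogen peroxide, OO
Why: Lewis-acid-assisted perhydrolysis of a 2,2-disubstituted oxetane, in which H2O2 attacks the activated tertiary carbon from the backside before a free cation forms, so C5 is inverted (2S oxetane to 3R hydroperoxide) and the primary alcohol is released.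

Step 11
Reactants: 18 but-2-ynoic acid; 19 (4R)-4-(diphenylmethyl)-1,3-oxazolidin-2-one
Product: 21 (4R)-3-(but-2-ynoyl)-4-(diphenylmethyl)-1,3-oxazolidin-2-one, via mixed anhydride 20 (not isolated)
Conditions: t-BuCOCl, Et3N, THF, −20 °C; then 19, LiCl, −20 °C → rt
Reagents that add atoms: none
Why: N-acylation of the oxazolidinone through the mixed pivalic anhydride, which is attacked at the less hindered ynoyl carbonyl; the auxiliary stereocenter is not touched.

Step 12
Reactants: 17 (3R,5R,10E,14E)-3-hydroperoxy-3,5-dimethyl-15-phenylpentadeca-10,14-dien-1-ol; 21 (4R)-3-(but-2-ynoyl)-4-(diphenylmethyl)-1,3-oxazolidin-2-one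
Product: 22 (4R)-4-(diphenylmethyl)-3-[(2E)-3-{[(3R,5R,10E,14E)-1-hydroxy-3,5-dimethyl-15-phenylpentadeca-10,14-dien-3-yl]peroxy}but-2-enoyl]-1,3-oxazolidin-2-one
Conditions: DABCO (0.2 equiv), CH2Cl2, 0 °C → rt, exclusion of light
Reagents that add atoms: none
Why: Proposed new method: the amine-catalysed oxa-Michael addition of O–H nucleophiles to 2-ynoyl acceptors, known for alcohols and phenols, is extended to a tertiary hydroperoxide, whose OOH is more acidic and more nucleophilic (α-effect) than the primary OH and should add alone to the β-carbon to give the thermodynamically preferred E vinylogous perester; the vinyl anion adduct has no epoxide-forming exit and no stereocenter is formed.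

Step 13
Reactants: 22 (4R)-4-(diphenylmethyl)-3-[(2E)-3-{[(3R,5R,10E,14E)-1-hydroxy-3,5-dimethyl-15-phenylpentadeca-10,14-dien-3-yl]peroxy}but-2-enoyl]-1,3-oxazolidin-2-one
Product: 24 (3R,5R,10E,14E)-3-({(2E)-4-[(4R)-4-(diphenylmethyl)-2-oxo-1,3-oxazolidin-3-yl]-4-oxobut-2-en-2-yl}peroxy)-3,5-dimethyl-15-phenylpentadeca-10,14-dienoic acid, via aldehyde 23 (not isolated)
Conditions: TEMPO (0.2 equiv), PhI(OAc)2 (2.2 equiv), MeCN/H2O 1:1, 0 °C → rt
Reagents that add atoms: water, O
Why: oxoammonium-mediated oxidation of the primary alcohol to the aldehyde and, through its hydrate, to the acid under non-basic conditions, so the β-peroxy aldehyde cannot eliminate and the alkenes, imide and O–O bond are not attacked.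

Step 14
Reactants: 24 (3R,5R,10E,14E)-3-({(2E)-4-[(4R)-4-(diphenylmethyl)-2-oxo-1,3-oxazolidin-3-yl]-4-oxobut-2-en-2-yl}peroxy)-3,5-dimethyl-15-phenylpentadeca-10,14-dienoic acid
Product: 26 (4R)-4-(diphenylmethyl)-3-({(3R,5R)-3,5-dimethyl-5-[(2R,7E,11E)-2-methyl-12-phenyldodeca-7,11-dien-1-yl]-1,2-dioxolan-3-yl}acetyl)-1,3-oxazolidin-2-one, via Barton ester 25 (not isolated)
Conditions: N-hydroxypyridine-2-thione, DCC, CH2Cl2, 0 °C, dark; then Yb(OTf)3 (2 equiv), CH2Cl2/THF, −78 °C; Bu3SnH (slow addition), visible light (tungsten lamp), −78 °C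
Reagents that add atoms: none
Why: Proposed new method: the acid is converted into its N-acyloxypyridine-2-thione, whose tin-radical-induced fragmentation releases CO2 and the primary radical at C4; this radical adds to C3, the β-carbon of the Yb-chelated (E)-β-peroxy-enoyl imide, and the resulting α-imide radical takes hydrogen from Bu3SnH (Barton reductive decarboxylation coupled to an intramolecular Giese addition). The closest known reaction types are the 5-exo radical cyclisation of β-alkoxyacrylates to 2-substituted tetrahydrofurans and the chelation-controlled radical conjugate addition to N-enoyl-4-(diphenylmethyl)oxazolidinones; new here is that the tether is an O–O bond. The 1,2-dioxolane closes in the 5-exo-trig mode, C5 is already set and is not touched, and the new quaternary center C3 is controlled by the auxiliary: in the s-cis chelate the diphenylmethyl group covers one face of the E alkene, so C4 should bond to the open face and give 3R, with the acyl arm cis to the side chain, a relation that C5 alone (CH3 against CH2R) could not enforce. The step needs ring closure to outrun γ-scission of the β-peroxyalkyl radical (epoxide plus enoxyl radical) and premature hydrogen transfer to C4; the Lewis acid lowers the acceptor LUMO, −78 °C disfavours the higher-barrier O–O cleavage, and a low stationary concentration of Bu3SnH leaves time for closure. The thiocarbonyl group is much the fastest trap for Bu3Sn•, which shields the O–O bonds from stannyl attack, and the remote alkenes stay untouched because the intramolecular addition to the activated alkene is far faster than any bimolecular addition at this dilution.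

Step 15
Reactants: 26 (4R)-4-(diphenylmethyl)-3-({(3R,5R)-3,5-dimethyl-5-[(2R,7E,11E)-2-methyl-12-phenyldodeca-7,11-dien-1-yl]-1,2-dioxolan-3-yl}acetyl)-1,3-oxazolidin-2-one
Product: 28 {(3R,5R)-3,5-dimethyl-5-[(2R,7E,11E)-2-methyl-12-phenyldodeca-7,11-dien-1-yl]-1,2-dioxolan-3-yl}acetic acid, via peroxy acid 27 (not isolated)
Conditions: LiOH, 30% aq. H2O2, THF/H2O, 0 °C; then aq. Na2SO3; then 1 M HCl
Reagents that add atoms: hydrogen peroxide, OO
Why: hydroperoxide anion attacks the exocyclic imide carbonyl selectively, the percarboxylate (not an epoxidising species while anionic) is reduced by sulfite before acidification, and the tetrasubstituted dioxolane and all three stereocenters should be unaffected.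

**Compound list**

1 | 1-phenylprop-2-en-1-ol (racemic) | C=CC(O)c1ccccc1 | starting material
2 | triethyl orthoacetate | CCOC(C)(OCC)OCC | starting material
3 | ethyl (4E)-5-phenylpent-4-enoate | CCOC(=O)CC/C=C/c1ccccc1 | intermediate
4 | (4E)-5-phenylpent-4-enal | O=CCC/C=C/c1ccccc1 | intermediate
5 | ethyl 6-bromohexanoate | CCOC(=O)CCCCCBr | starting material
6 | 1-phenyl-1H-tetrazole-5-thiol | Sc1nnnn1-c1ccccc1 | starting material
7 | ethyl 6-[(1-phenyl-1H-tetrazol-5-yl)sulfanyl]hexanoate | CCOC(=O)CCCCCSc1nnnn1-c1ccccc1 | intermediate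
8 | ethyl 6-[(1-phenyl-1H-tetrazol-5-yl)sulfinyl]hexanoate (racemic at S) | CCOC(=O)CCCCCS(=O)c1nnnn1-c1ccccc1 | intermediate
9 | ethyl 6-[(1-phenyl-1H-tetrazol-5-yl)sulfonyl]hexanoate | CCOC(=O)CCCCCS(=O)(=O)c1nnnn1-c1ccccc1 | intermediate
10 | ethyl (6E,10E)-11-phenylundeca-6,10-dienoate | CCOC(=O)CCCC/C=C/CC/C=C/c1ccccc1 | intermediate
11 | (6E,10E)-11-phenylundeca-6,10-dienal | O=CCCCC/C=C/CC/C=C/c1ccccc1 | intermediate
12 | 1-(triphenyl-λ5-phosphanylidene)propan-2-one | CC(=O)C=P(c1ccccc1)(c1ccccc1)c1ccccc1 | starting material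
13 | (3E,9E,13E)-14-phenyltetradeca-3,9,13-trien-2-one | CC(=O)/C=C/CCCC/C=C/CC/C=C/c1ccccc1 | intermediate
14 | (4R,9E,13E)-4-methyl-14-phenyltetradeca-9,13-dien-2-one | C[C@H](CCCC/C=C/CC/C=C/c1ccccc1)CC(C)=O | intermediate
15 | (2S)-2-methyl-2-[(2R,7E,11E)-2-methyl-12-phenyldodeca-7,11-dien-1-yl]oxirane | C[C@H](CCCC/C=C/CC/C=C/c1ccccc1)C[C@@]1(C)CO1 | intermediate
16 | (2S)-2-methyl-2-[(2R,7E,11E)-2-methyl-12-phenyldodeca-7,11-dien-1-yl]oxetane | C[C@H](CCCC/C=C/CC/C=C/c1ccccc1)C[C@@]1(C)CCO1 | intermediate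
17 | (3R,5R,10E,14E)-3-hydroperoxy-3,5-dimethyl-15-phenylpentadeca-10,14-dien-1-ol | C[C@H](CCCC/C=C/CC/C=C/c1ccccc1)C[C@](C)(CCO)OO | intermediate
18 | but-2-ynoic acid | CC#CC(=O)O | starting material
19 | (4R)-4-(diphenylmethyl)-1,3-oxazolidin-2-one | O=C1N[C@@H](CO1)C(c1ccccc1)c1ccccc1 | starting material
20 | but-2-ynoic 2,2-dimethylpropanoic anhydride | CC#CC(=O)OC(=O)C(C)(C)C | intermediate
21 | (4R)-3-(but-2-ynoyl)-4-(diphenylmethyl)-1,3-oxazolidin-2-one | CC#CC(=O)N1[C@H](C(c2ccccc2)c2ccccc2)COC1=O | intermediate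
22 | (4R)-4-(diphenylmethyl)-3-[(2E)-3-{[(3R,5R,10E,14E)-1-hydroxy-3,5-dimethyl-15-phenylpentadeca-10,14-dien-3-yl]peroxy}but-2-enoyl]-1,3-oxazolidin-2-one | C[C@H](CCCC/C=C/CC/C=C/c1ccccc1)C[C@](C)(CCO)OO/C(C)=C/C(=O)N1[C@H](C(c2ccccc2)c2ccccc2)COC1=O | intermediate
23 | (3R,5R,10E,14E)-3-({(2E)-4-[(4R)-4-(diphenylmethyl)-2-oxo-1,3-oxazolidin-3-yl]-4-oxobut-2-en-2-yl}peroxy)-3,5-dimethyl-15-phenylpentadeca-10,14-dienal | C[C@H](CCCC/C=C/CC/C=C/c1ccccc1)C[C@](C)(CC=O)OO/C(C)=C/C(=O)N1[C@H](C(c2ccccc2)c2ccccc2)COC1=O | intermediate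
24 | (3R,5R,10E,14E)-3-({(2E)-4-[(4R)-4-(diphenylmethyl)-2-oxo-1,3-oxazolidin-3-yl]-4-oxobut-2-en-2-yl}peroxy)-3,5-dimethyl-15-phenylpentadeca-10,14-dienoic acid | C[C@H](CCCC/C=C/CC/C=C/c1ccccc1)C[C@](C)(CC(=O)O)OO/C(C)=C/C(=O)N1[C@H](C(c2ccccc2)c2ccccc2)COC1=O | intermediate
25 | 2-thioxopyridin-1(2H)-yl ester of acid 24 (Barton ester) | C[C@H](CCCC/C=C/CC/C=C/c1ccccc1)C[C@](C)(CC(=O)ON1C=CC=CC1=S)OO/C(C)=C/C(=O)N1[C@H](C(c2ccccc2)c2ccccc2)COC1=O | intermediate
26 | (4R)-4-(diphenylmethyl)-3-({(3R,5R)-3,5-dimethyl-5-[(2R,7E,11E)-2-methyl-12-phenyldodeca-7,11-dien-1-yl]-1,2-dioxolan-3-yl}acetyl)-1,3-oxazolidin-2-one | C[C@H](CCCC/C=C/CC/C=C/c1ccccc1)C[C@]1(C)C[C@](C)(CC(=O)N2[C@H](C(c3ccccc3)c3ccccc3)COC2=O)OO1 | intermediate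
27 | {(3R,5R)-3,5-dimethyl-5-[(2R,7E,11E)-2-methyl-12-phenyldodeca-7,11-dien-1-yl]-1,2-dioxolan-3-yl}ethaneperoxoic acid (as lithium salt in the flask) | C[C@H](CCCC/C=C/CC/C=C/c1ccccc1)C[C@]1(C)C[C@](C)(CC(=O)OO)OO1 | intermediate
28 | {(3R,5R)-3,5-dimethyl-5-[(2R,7E,11E)-2-methyl-12-phenyldodeca-7,11-dien-1-yl]-1,2-dioxolan-3-yl}acetic acid | C[C@H](CCCC/C=C/CC/C=C/c1ccccc1)C[C@]1(C)C[C@](C)(CC(=O)O)OO1 | target

**Step count**

Total steps: 15. Longest linear sequence: 12 steps (steps 3 to 10 and 12 to 15, from 5 and 6 to 28).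

**Steps most likely to fail**

Step 14 (key step). What may go wrong: γ-scission of the β-peroxyalkyl radical with O–O cleavage before ring closure, premature hydrogen transfer to C4, Lewis-acid-induced heterolysis of the vinylogous perester, or insufficient facial control at C3. The fallback is the known peroxy hemiketal and cyclic peroxycarbenium chemistry; it closes the ring through O2–C3 and sets out from 17. The hydroperoxide is masked with 2-methoxypropene and PPTS as the peroxyketal alcohol F1, and the primary alcohol is oxidised with Dess–Martin periodinane to the aldehyde F2. MeMgBr at −78 °C gives the carbinol F3, and a second Dess–Martin oxidation gives the methyl ketone F4. TsOH in methanol removes the ketal, and the β-hydroperoxy ketone closes to the 3-methoxy-1,2-dioxolane F5. TiCl4 at −78 °C then forms the ring peroxycarbenium ion, which is trapped by 1-(tert-butyldimethylsilyloxy)-1-(ethylsulfanyl)ethene to give the thioester F6 together with its C3 epimer, to be separated by chromatography. Hydrolysis with LiOH and H2O2 returns to the route at 28.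

Step 12. What may go wrong: acyl transfer from the imide to the hydroperoxide with loss of the auxiliary, competing addition of the primary hydroxyl, or formation of E/Z mixtures that would erode the later facial control. The fallback is the known annulation of a peroxycarbenium ion with an alkene; it sets out from 14. Methylenation with Ph3P=CH2 gives the alkene F7. Separately, commercial ethyl 3-methylbut-3-enoate is ozonised in methanol to the hydroperoxy ketal F8, which is silylated with Et3SiOTf and 2,6-lutidine to the silyl peroxyketal F9. SnCl4 at −78 °C ionises F9; the 1,1-disubstituted alkene of F7, the most nucleophilic of its three alkenes, attacks through its CH2 terminus and the tertiary cation is captured by the silyl peroxide oxygen. This should give the ethyl ester F10 without control at C3 and C5, so the (3R,5R) isomer is separated by chromatography; saponification with LiOH returns to the route at 28.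

Step 10. What may go wrong: ionisation to a free tertiary cation with loss of stereochemical fidelity at C5, elimination to a homoallylic alcohol, or low conversion. The fallback sets out from 14: the methylene transfer of step 9 is stopped after its first stage and the epoxide 15 is isolated. Perhydrolysis with H2O2 in Et2O catalysed by H3PMo12O40 opens the more strained ring at the tertiary carbon with inversion and gives the β-hydroxy hydroperoxide F11. Addition to 21 under the conditions of step 12 gives the vinylogous perester alcohol F12, and I2, PPh3 and imidazole convert it into the β-iodo peroxide F13. Bu3SnH with Et3B/O2 and Yb(OTf)3 at −78 °C generates the same C4 radical by iodine abstraction and closes the same C4–C3 bond, returning to the route at 26.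

Further compounds
F1 | step 14 | (3R,5R,10E,14E)-3-[(2-methoxypropan-2-yl)peroxy]-3,5-dimethyl-15-phenylpentadeca-10,14-dien-1-ol | C[C@H](CCCC/C=C/CC/C=C/c1ccccc1)C[C@](C)(CCO)OOC(C)(C)OC
F2 | step 14 | (3R,5R,10E,14E)-3-[(2-methoxypropan-2-yl)peroxy]-3,5-dimethyl-15-phenylpentadeca-10,14-dienal | C[C@H](CCCC/C=C/CC/C=C/c1ccccc1)C[C@](C)(CC=O)OOC(C)(C)OC
F3 | step 14 | (4R,6R,11E,15E)-4-[(2-methoxypropan-2-yl)peroxy]-4,6-dimethyl-16-phenylhexadeca-11,15-dien-2-ol (both C2 epimers) | C[C@H](CCCC/C=C/CC/C=C/c1ccccc1)C[C@](C)(CC(C)O)OOC(C)(C)OC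
F4 | step 14 | (4R,6R,11E,15E)-4-[(2-methoxypropan-2-yl)peroxy]-4,6-dimethyl-16-phenylhexadeca-11,15-dien-2-one | C[C@H](CCCC/C=C/CC/C=C/c1ccccc1)C[C@](C)(CC(C)=O)OOC(C)(C)OC
F5 | step 14 | (5R)-3-methoxy-3,5-dimethyl-5-[(2R,7E,11E)-2-methyl-12-phenyldodeca-7,11-dien-1-yl]-1,2-dioxolane (both C3 anomers) | C[C@H](CCCC/C=C/CC/C=C/c1ccccc1)C[C@]1(C)CC(C)(OC)OO1
F6 | step 14 | S-ethyl {(3R,5R)-3,5-dimethyl-5-[(2R,7E,11E)-2-methyl-12-phenyldodeca-7,11-dien-1-yl]-1,2-dioxolan-3-yl}ethanethioate | C[C@H](CCCC/C=C/CC/C=C/c1ccccc1)C[C@]1(C)C[C@](C)(CC(=O)SCC)OO1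
F7 | step 12 | (4R,9E,13E)-2,4-dimethyl-14-phenyltetradeca-1,9,13-triene | C=C(C)C[C@H](C)CCCC/C=C/CC/C=C/c1ccccc1
F8 | step 12 | ethyl 3-hydroperoxy-3-methoxybutanoate (racemic) | CCOC(=O)CC(C)(OC)OO
F9 | step 12 | ethyl 3-methoxy-3-[(triethylsilyl)peroxy]butanoate (racemic) | CCOC(=O)CC(C)(OC)OO[Si](CC)(CC)CC
F10 | step 12 | ethyl {(3R,5R)-3,5-dimethyl-5-[(2R,7E,11E)-2-methyl-12-phenyldodeca-7,11-dien-1-yl]-1,2-dioxolan-3-yl}acetate | C[C@H](CCCC/C=C/CC/C=C/c1ccccc1)C[C@]1(C)C[C@](C)(CC(=O)OCC)OO1
F11 | step 10 | (2R,4R,9E,13E)-2-hydroperoxy-2,4-dimethyl-14-phenyltetradeca-9,13-dien-1-ol | C[C@H](CCCC/C=C/CC/C=C/c1ccccc1)C[C@](C)(CO)OO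
F12 | step 10 | (4R)-4-(diphenylmethyl)-3-[(2E)-3-{[(2R,4R,9E,13E)-1-hydroxy-2,4-dimethyl-14-phenyltetradeca-9,13-dien-2-yl]peroxy}but-2-enoyl]-1,3-oxazolidin-2-one | C[C@H](CCCC/C=C/CC/C=C/c1ccccc1)C[C@](C)(CO)OO/C(C)=C/C(=O)N1[C@H](C(c2ccccc2)c2ccccc2)COC1=O
F13 | step 10 | (4R)-4-(diphenylmethyl)-3-[(2E)-3-{[(2R,4R,9E,13E)-1-iodo-2,4-dimethyl-14-phenyltetradeca-9,13-dien-2-yl]peroxy}but-2-enoyl]-1,3-oxazolidin-2-one | C[C@H](CCCC/C=C/CC/C=C/c1ccccc1)C[C@](C)(CI)OO/C(C)=C/C(=O)N1[C@H](C(c2ccccc2)c2ccccc2)COC1=O
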